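**Retrosynthetic overview**
1. Rings A and B are bought as phloroglucinol 1 and 2,4-dihydroxyphenylacetic acid 2; the aryl–carbonyl bond between them is the first disconnection (Friedel–Crafts acylation through lactone 3), leading back from deoxybenzoin 4.
2. Both prenyl groups are cut from ring A as prenyl bromide 5 (double C-alkylation of the acylphloroglucinol, 4 to 6); the para phenol of ring B is masked with TIPSCl 7 (6 to 8), so that only the ortho phenol can build the pyran.
3. Key disconnection: rings D and C are opened together, back to 8, prenal 9 and DMF-DMA 10.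
4. Order of ring formation in that one flask: ring D first (o-quinone methide 11, oxa-6π closure to chromene ketone 12), then ring C (enaminone 13 closing to silyl isoflavone 14), then fluoride frees Kanzonol L 15.

Assumption: the given SMILES has no stereocentre and no stereogenic double bond, so 15 is achiral and the route needs no stereocontrol.

**Step 1**
Reactants: 1 phloroglucinol; 2 2,4-dihydroxyphenylacetic acid
Product: 4 2-(2,4-dihydroxyphenyl)-1-(2,4,6-trihydroxyphenyl)ethan-1-one, via lactone 3 (not isolated)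
Conditions: BF3·OEt2 (neat, as solvent), 80 °C, 2 h; then aq NaOAc
Reagents that add atoms: none
Why: Nencki-type Friedel–Crafts C-acylation, in which acid 2 closes to lactone 3 in BF3·OEt2 and this activated aryl ester acylates the symmetric, electron-rich triol 1 at carbon only once, because product 4 is held as a deactivated BF2 chelate that also resists cyclodehydration; no stereocentre is formed.

**Step 2**
Reactants: 4 2-(2,4-dihydroxyphenyl)-1-(2,4,6-trihydroxyphenyl)ethan-1-one; 5 prenyl bromide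
Product: 6 2-(2,4-dihydroxyphenyl)-1-[2,4,6-trihydroxy-3,5-bis(3-methylbut-2-en-1-yl)phenyl]ethan-1-one
Conditions: prenyl bromide (2.2 equiv), 10% aq KOH (3 equiv), 0 °C, 2 h; then 1 M HCl
Reagents that add atoms: prenyl bromide 5, CC(C)=CCBr
Why: Double C-alkylation (SN2) of an acylphloroglucinol polyanion in water, where the two equivalent free carbons of ring A are far more nucleophilic than any oxygen or than the less acidic resorcinol ring B, so both prenyl groups go to the positions flanking the para hydroxyl; no stereocentre is formed.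

**Step 3**
Reactants: 6 2-(2,4-dihydroxyphenyl)-1-[2,4,6-trihydroxy-3,5-bis(3-methylbut-2-en-1-yl)phenyl]ethan-1-one; 7 chlorotri(propan-2-yl)silane (TIPSCl)
Product: 8 2-{2-hydroxy-4-[(triisopropylsilyl)oxy]phenyl}-1-[2,4,6-trihydroxy-3,5-bis(3-methylbut-2-en-1-yl)phenyl]ethan-1-one
Conditions: TIPSCl (1.1 equiv), imidazole (2.5 equiv), DMF, 0 °C
Reagents that add atoms: TIPSCl 7, CC(C)[Si](Cl)(C(C)C)C(C)C
Why: Sterically controlled O-silylation, since the para hydroxyl of ring B is the only phenol with two free ortho positions and no neighbouring carbonyl, and silyl groups that land on the acidic phenols of ring A are labile enough to be shed on aqueous work-up; no stereocentre is formed.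

**Step 4**
Reactants: 8 2-{2-hydroxy-4-[(triisopropylsilyl)oxy]phenyl}-1-[2,4,6-trihydroxy-3,5-bis(3-methylbut-2-en-1-yl)phenyl]ethan-1-one; 9 3-methylbut-2-enal (prenal); 10 N,N-dimethylformamide dimethyl acetal (DMF-DMA)
Product: 15 Kanzonol L [5,7-dihydroxy-3-(5-hydroxy-2,2-dimethyl-2H-chromen-8-yl)-6,8-bis(3-methylbut-2-en-1-yl)-4H-chromen-4-one], via o-quinone methide 11 (not isolated), via chromene ketone 12 (not isolated), via enaminone 13 (not isolated), via silyl isoflavone 14 (not isolated)
Conditions: prenal (2 equiv), ethylenediammonium diacetate (20 mol %), xylene, 130 °C; then Me2NCH(OMe)2 (2.5 equiv), 60–70 °C; then Bu4NF, AcOH (1:1), THF, 0 °C to rt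
Reagents that add atoms: prenal 9, CC(C)=CC=O; DMF-DMA 10, COC(OC)N(C)C
Why: Telescoped double annulation built from known reactions, in which amine-salt-catalysed Knoevenagel-type condensation of prenal at the only free ortho carbon of the one free phenol of ring B gives o-quinone methide 11, which closes by oxa-6π electrocyclisation to the 2,2-dimethylchromene (ring D, formal [3+3] annulation), DMF-DMA then aminomethylenates the ketone CH2 and enaminone 13 cyclises through either of the two equivalent ortho phenols of ring A with loss of dimethylamine (ring C, enaminone route to isoflavones), and buffered fluoride finally cleaves the aryl silyl ether; no stereocentre is formed.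

**Compound list**
1 | phloroglucinol (benzene-1,3,5-triol) | Oc1cc(O)cc(O)c1 | starting material
2 | 2,4-dihydroxyphenylacetic acid | OC(=O)Cc1ccc(O)cc1O | starting material
3 | 6-hydroxy-1-benzofuran-2(3H)-one (lactone of 2, not isolated) | O=C1Cc2ccc(O)cc2O1 | intermediate
4 | 2-(2,4-dihydroxyphenyl)-1-(2,4,6-trihydroxyphenyl)ethan-1-one | O=C(Cc1ccc(O)cc1O)c1c(O)cc(O)cc1O | intermediate
5 | prenyl bromide (1-bromo-3-methylbut-2-ene) | CC(C)=CCBr | starting material
6 | 2-(2,4-dihydroxyphenyl)-1-[2,4,6-trihydroxy-3,5-bis(3-methylbut-2-en-1-yl)phenyl]ethan-1-one | O=C(Cc1ccc(O)cc1O)c1c(O)c(CC=C(C)C)c(O)c(CC=C(C)C)c1O | intermediate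
7 | chlorotri(propan-2-yl)silane (TIPSCl) | CC(C)[Si](Cl)(C(C)C)C(C)C | starting material
8 | 2-{2-hydroxy-4-[(triisopropylsilyl)oxy]phenyl}-1-[2,4,6-trihydroxy-3,5-bis(3-methylbut-2-en-1-yl)phenyl]ethan-1-one | O=C(Cc1ccc(O[Si](C(C)C)(C(C)C)C(C)C)cc1O)c1c(O)c(CC=C(C)C)c(O)c(CC=C(C)C)c1O | intermediate
9 | 3-methylbut-2-enal (prenal) | CC(C)=CC=O | starting material
10 | N,N-dimethylformamide dimethyl acetal (DMF-DMA) | COC(OC)N(C)C | starting material
11 | (6Z)-6-(3-methylbut-2-en-1-ylidene)-2-{2-oxo-2-[2,4,6-trihydroxy-3,5-bis(3-methylbut-2-en-1-yl)phenyl]ethyl}-5-[(triisopropylsilyl)oxy]cyclohexa-2,4-dien-1-one (o-quinone methide, not isolated) | O=C(CC1=CC=C(O[Si](C(C)C)(C(C)C)C(C)C)/C(=C/C=C(C)C)C1=O)c1c(O)c(CC=C(C)C)c(O)c(CC=C(C)C)c1O | intermediate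
12 | 2-{2,2-dimethyl-5-[(triisopropylsilyl)oxy]-2H-chromen-8-yl}-1-[2,4,6-trihydroxy-3,5-bis(3-methylbut-2-en-1-yl)phenyl]ethan-1-one (chromene ketone, not isolated) | O=C(Cc1ccc(O[Si](C(C)C)(C(C)C)C(C)C)c2C=CC(C)(C)Oc12)c1c(O)c(CC=C(C)C)c(O)c(CC=C(C)C)c1O | intermediate
13 | (2E)-3-(dimethylamino)-2-{2,2-dimethyl-5-[(triisopropylsilyl)oxy]-2H-chromen-8-yl}-1-[2,4,6-trihydroxy-3,5-bis(3-methylbut-2-en-1-yl)phenyl]prop-2-en-1-one (enaminone, not isolated) | O=C(/C(=C/N(C)C)c1ccc(O[Si](C(C)C)(C(C)C)C(C)C)c2C=CC(C)(C)Oc12)c1c(O)c(CC=C(C)C)c(O)c(CC=C(C)C)c1O | intermediate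
14 | 5,7-dihydroxy-3-{2,2-dimethyl-5-[(triisopropylsilyl)oxy]-2H-chromen-8-yl}-6,8-bis(3-methylbut-2-en-1-yl)-4H-chromen-4-one (silyl isoflavone, not isolated) | CC(C)=CCc1c(O)c(CC=C(C)C)c2occ(-c3ccc(O[Si](C(C)C)(C(C)C)C(C)C)c4c3OC(C)(C)C=C4)c(=O)c2c1O | intermediate
15 | Kanzonol L, 5,7-dihydroxy-3-(5-hydroxy-2,2-dimethyl-2H-chromen-8-yl)-6,8-bis(3-methylbut-2-en-1-yl)-4H-chromen-4-one (achiral) | CC(C)=CCc1c(O)c(CC=C(C)C)c2occ(-c3ccc(O)c4c3OC(C)(C)C=C4)c(=O)c2c1O | target

**Totals**
Total step count: 4. Longest linear sequence: 4 steps (from 1 or 2 to 15).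

**Steps most likely to fail, each with one fallback**

Step 2 (double C-prenylation of 4). The risks are mono- and over-alkylation and some alkylation of the free resorcinol ring B. The fallback changes the protecting-group strategy; it sets out from 2 and comes back at 6. Acid 2 is lactonised on its own (p-toluenesulfonic acid cat., PhMe, Dean–Stark) to 3, isolated here. Its single phenol is sulfonylated (TsCl, pyridine, CH2Cl2, 0 °C) to 2-oxo-2,3-dihydro-1-benzofuran-6-yl 4-methylbenzenesulfonate F1. F1 acylates 1 in BF3·OEt2 (80 °C) to 3-hydroxy-4-[2-oxo-2-(2,4,6-trihydroxyphenyl)ethyl]phenyl 4-methylbenzenesulfonate F2, whose ring B is deactivated. Prenylation as in Step 2 can then only hit ring A and gives 3-hydroxy-4-{2-oxo-2-[2,4,6-trihydroxy-3,5-bis(3-methylbut-2-en-1-yl)phenyl]ethyl}phenyl 4-methylbenzenesulfonate F3. KOH in aqueous MeOH (65 °C) removes the sulfonate at the base-stable deoxybenzoin stage and delivers 6. F3 is not carried further as such, because removing a sulfonate from the base-sensitive isoflavone would be much harsher than fluoride.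

Step 3 (silylation of one phenol out of five). The fallback changes the order of events; it sets out from 6 and comes back at 14. Ring C is closed first (DMF-DMA, THF, 60 °C) to 3-(2,4-dihydroxyphenyl)-5,7-dihydroxy-6,8-bis(3-methylbut-2-en-1-yl)-4H-chromen-4-one F4. In F4 the ortho phenol of ring B is hydrogen-bonded to the C4 carbonyl, the 5-OH is chelated and the 7-OH sits between two prenyl groups. TIPSCl/imidazole can therefore reach only the para phenol and gives 5,7-dihydroxy-3-{2-hydroxy-4-[(triisopropylsilyl)oxy]phenyl}-6,8-bis(3-methylbut-2-en-1-yl)-4H-chromen-4-one F5. Prenal with ethylenediammonium diacetate (xylene, 130 °C) then builds ring D on F5 and gives 14, which is desilylated as in Step 4.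

Step 4 (the riskiest). It needs intermolecular C–C bond formation at a flanked carbon of ring B next to a bulky silyl ether, in a molecule with four free phenols and an enolisable ketone; O-methylation of the acidic phenols by DMF-DMA is a second risk. The fallback delivers the five-carbon unit through oxygen and a sigmatropic shift instead of intermolecular C-attack; it sets out from 8 and comes back at 12. The one unhindered phenol of 8 is O-alkylated with 3-chloro-3-methylbut-1-yne (DBU, CuCl2 cat., MeCN, 0 °C) to 2-{2-[(2-methylbut-3-yn-2-yl)oxy]-4-[(triisopropylsilyl)oxy]phenyl}-1-[2,4,6-trihydroxy-3,5-bis(3-methylbut-2-en-1-yl)phenyl]ethan-1-one F6. Heating F6 in xylene at 130 °C triggers aromatic propargyl Claisen rearrangement to the only free ortho carbon, a 1,5-hydrogen shift to the same o-quinone methide 11, and oxa-6π closure to 12. DMF-DMA and buffered fluoride are then added as in Step 4.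

**Further compounds**
F1 | step 2 | 2-oxo-2,3-dihydro-1-benzofuran-6-yl 4-methylbenzenesulfonate | Cc1ccc(cc1)S(=O)(=O)Oc1ccc2CC(=O)Oc2c1
F2 | step 2 | 3-hydroxy-4-[2-oxo-2-(2,4,6-trihydroxyphenyl)ethyl]phenyl 4-methylbenzenesulfonate | Cc1ccc(cc1)S(=O)(=O)Oc1ccc(CC(=O)c2c(O)cc(O)cc2O)c(O)c1
F3 | step 2 | 3-hydroxy-4-{2-oxo-2-[2,4,6-trihydroxy-3,5-bis(3-methylbut-2-en-1-yl)phenyl]ethyl}phenyl 4-methylbenzenesulfonate | Cc1ccc(cc1)S(=O)(=O)Oc1ccc(CC(=O)c2c(O)c(CC=C(C)C)c(O)c(CC=C(C)C)c2O)c(O)c1
F4 | step 3 | 3-(2,4-dihydroxyphenyl)-5,7-dihydroxy-6,8-bis(3-methylbut-2-en-1-yl)-4H-chromen-4-one | CC(C)=CCc1c(O)c(CC=C(C)C)c2occ(-c3ccc(O)cc3O)c(=O)c2c1O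
F5 | step 3 | 5,7-dihydroxy-3-{2-hydroxy-4-[(triisopropylsilyl)oxy]phenyl}-6,8-bis(3-methylbut-2-en-1-yl)-4H-chromen-4-one | CC(C)=CCc1c(O)c(CC=C(C)C)c2occ(-c3ccc(O[Si](C(C)C)(C(C)C)C(C)C)cc3O)c(=O)c2c1O
F6 | step 4 | 2-{2-[(2-methylbut-3-yn-2-yl)oxy]-4-[(triisopropylsilyl)oxy]phenyl}-1-[2,4,6-trihydroxy-3,5-bis(3-methylbut-2-en-1-yl)phenyl]ethan-1-one | C#CC(C)(C)Oc1cc(O[Si](C(C)C)(C(C)C)C(C)C)ccc1CC(=O)c1c(O)c(CC=C(C)C)c(O)c(CC=C(C)C)c1O
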